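The γ-lactone is disconnected into a C5–O1–C2 unit and a C3–C4 unit: oxazole C2–O1–C5 adds across an alkyne. The feature exploited is the 2-hydroxyl of ring B (the 2,4-dihydroxy-3-methoxyphenyl ring on the C3 benzyl group), which can reach lactone carbon C2 through a six-membered ring and so acts as a traceless tether. The precursor is a 5-aryloxy-4-methyloxazole whose aryl group carries an ortho 4-arylbut-2-ynyl chain. One thermolysis (intramolecular Diels–Alder reaction, then loss of acetonitrile) forms C2–C3 and C4–C5; hydrolysis of the 2-aryloxyfuran frees the phenol and gives the 3,4-dibenzylbutenolide. Carboxylate-directed asymmetric hydrogenation, C3 epimerisation and debenzylation complete the synthesis.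

Key step: step 10

Remark: lactone atoms are numbered O1, C2 (C=O), C3, C4, C5; ring A is the 4-hydroxy-3-methoxyphenyl ring on the C4 benzyl group, ring B the 2,4-dihydroxy-3-methoxyphenyl ring on the C3 benzyl group.
Assumption: the facial sense of the hydrogenation in step 11 cannot be predicted with confidence; it is to be assigned in a pilot run, and the antipodal ligand is used if the sense proves opposite to the one drawn.

Step 1
Reactants: 1 2-methoxyresorcinol
Product: 2 2,4-dihydroxy-3-methoxybenzaldehyde
Conditions: POCl3, DMF, MeCN, 0 °C to rt; then H2O, 50 °C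
Reagents that add atoms: N,N-dimethylformamide CN(C)C=O (formyl carbon); water O (formyl oxygen)
Why: Vilsmeier–Haack formylation of an electron-rich arene; the two activated positions (ortho to one hydroxyl, para to the other) are equivalent by symmetry, so a single aldehyde should form, and any aryl formate is hydrolysed in the aqueous stage.

Step 2
Reactants: 2 2,4-dihydroxy-3-methoxybenzaldehyde
Product: 3 4-(benzyloxy)-2-hydroxy-3-methoxybenzaldehyde
Conditions: BnBr (1.05 equiv), KHCO3, KI (cat.), MeCN, 60 °C
Reagents that add atoms: benzyl bromide BrCc1ccccc1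
Why: Williamson ether synthesis under weak-base control; the 4-hydroxyl para to the formyl group is the more acidic and is not held in the hydrogen bond that deactivates the 2-hydroxyl, so benzylation should occur at O4.

Step 3
Reactants: 3 4-(benzyloxy)-2-hydroxy-3-methoxybenzaldehyde
Product: 4 tert-butyl [3-(benzyloxy)-6-formyl-2-methoxyphenyl] carbonate
Conditions: Boc2O, i-Pr2NEt, DMAP (cat.), THF, rt
Reagents that add atoms: di-tert-butyl dicarbonate CC(C)(C)OC(=O)OC(=O)OC(C)(C)C
Why: DMAP-catalysed carbonate formation on the remaining phenol; the aryl tert-butyl carbonate is the latent trigger for the ortho-quinone methide of step 7.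

Step 4
Reactants: 4 tert-butyl [3-(benzyloxy)-6-formyl-2-methoxyphenyl] carbonate
Product: 5 tert-butyl [3-(benzyloxy)-6-(hydroxymethyl)-2-methoxyphenyl] carbonate
Conditions: BH3·THF, THF, 0 °C; then MeOH, aqueous work-up
Reagents that add atoms: none
Why: borane reduction of the aldehyde runs through a non-basic alkoxyborane, so the carbonate should neither migrate nor eliminate before step 7.

Step 5
Reactants: 6 [4-(benzyloxy)-3-methoxyphenyl]methanol
Product: 7 1-(benzyloxy)-4-(bromomethyl)-2-methoxybenzene
Conditions: PBr3, CH2Cl2, 0 °C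
Reagents that add atoms: phosphorus tribromide BrP(Br)Br
Why: alcohol-to-bromide substitution with PBr3; the electron-rich benzylic bromide is used directly without storage.

Step 6
Reactants: 7 1-(benzyloxy)-4-(bromomethyl)-2-methoxybenzene
Product: 8 1-(benzyloxy)-2-methoxy-4-(prop-2-yn-1-yl)benzene
Conditions: HC≡CMgBr (3 equiv), CuCl (10 mol %), THF, 50 °C
Reagents that add atoms: ethynylmagnesium bromide C#C[Mg]Br
Why: copper-catalysed sp3–sp coupling of a benzylic bromide with an alkynyl Grignard reagent; excess acetylide suppresses double benzylation and the weakly basic medium should avoid propargyl-to-allene isomerisation.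

Step 7
Reactants: 5 tert-butyl [3-(benzyloxy)-6-(hydroxymethyl)-2-methoxyphenyl] carbonate; 8 1-(benzyloxy)-2-methoxy-4-(prop-2-yn-1-yl)benzene
Product: 11 3-(benzyloxy)-6-{4-[4-(benzyloxy)-3-methoxyphenyl]but-2-yn-1-yl}-2-methoxyphenol, via alkynylmagnesium bromide 9 (not isolated), via ortho-quinone methide 10 (not isolated)
Conditions: 8 (2.4 equiv), EtMgBr (2.3 equiv), THF, 0 °C to rt; then 5, −78 °C to rt; aq NH4Cl
Reagents that add atoms: none
Why: anionic ortho-quinone methide generation and 1,4-addition; the magnesium alkoxide of 5 takes the Boc group from the phenol oxygen, the phenoxide expels tert-butyl carbonate to give 10, and 9 adds to the exocyclic methylene, restoring the arene with the free 2-hydroxyl.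

Step 8
Reactants: 11 3-(benzyloxy)-6-{4-[4-(benzyloxy)-3-methoxyphenyl]but-2-yn-1-yl}-2-methoxyphenol; 12 N-formyl-DL-alanine
Product: 13 3-(benzyloxy)-6-{4-[4-(benzyloxy)-3-methoxyphenyl]but-2-yn-1-yl}-2-methoxyphenyl 2-formamidopropanoate (racemic)
Conditions: EDC·HCl, DMAP (cat.), CH2Cl2, 0 °C to rt
Reagents that add atoms: none
Why: Steglich esterification of the hindered phenol; scrambling of the alanine centre through the azlactone is irrelevant because this carbon becomes sp2 in step 9.

Step 9
Reactants: 13 3-(benzyloxy)-6-{4-[4-(benzyloxy)-3-methoxyphenyl]but-2-yn-1-yl}-2-methoxyphenyl 2-formamidopropanoate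
Product: 14 5-(3-(benzyloxy)-6-{4-[4-(benzyloxy)-3-methoxyphenyl]but-2-yn-1-yl}-2-methoxyphenoxy)-4-methyl-1,3-oxazole
Conditions: P2O5, CHCl3, reflux; cold aq NaHCO3 work-up
Reagents that add atoms: none
Why: Robinson–Gabriel-type cyclodehydration of an N-formyl α-amino ester (the classical P2O5 route to 5-alkoxy-4-methyloxazoles); the formamide oxygen closes onto the activated ester carbonyl and water is lost with the aryloxy group kept at oxazole C5.

Step 10
Reactants: 14 5-(3-(benzyloxy)-6-{4-[4-(benzyloxy)-3-methoxyphenyl]but-2-yn-1-yl}-2-methoxyphenoxy)-4-methyl-1,3-oxazole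
Product: 17 3-[4-(benzyloxy)-2-hydroxy-3-methoxybenzyl]-4-[4-(benzyloxy)-3-methoxybenzyl]furan-2(5H)-one, via Diels–Alder adduct 15 (not isolated), via furochromene 16 (not isolated)
Conditions: o-dichlorobenzene (0.01 M, degassed), 180 °C; then 1 M aq HCl, THF, rt
Reagents that add atoms: water O (lactone carbonyl oxygen)
Why: Intramolecular Diels–Alder reaction of the oxazole 2-azadiene (C2=N3–C4=C5) with the tethered alkyne gives the 7-oxa-2-azabicyclo[2.2.1]heptadiene 15, which loses acetonitrile by cycloreversion to the aromatic 2-aryloxyfuran 16; the new bonds join oxazole C5 to the alkyne carbon next to ring B (lactone C2–C3) and oxazole C2 to the alkyne carbon next to ring A (lactone C5–C4). The closest known reaction type is the intramolecular oxazole–alkyne Diels–Alder/retro-Diels–Alder conversion of alkyne-tethered 5-alkoxyoxazoles into 2-alkoxyfurans and then butenolides. The five-membered oxygen ring is closed by [4+2] cycloaddition across oxazole C2 and C5 followed by retro-[4+2], and the temporary six-membered pyran ring of 16 is closed by the tether in the same cycloaddition and reopened in the work-up. No stereocentre survives the step: the bridgehead centres of 15 are lost on cycloreversion and C3 and C4 emerge sp2. The selectivity needed is regiochemical (which alkyne carbon meets oxazole C5) and is secured by the four-atom tether O–C(aryl)–C(aryl)–CH2, which allows only the six-membered mode, while intramolecularity and irreversible loss of the nitrile compensate for the unactivated alkyne. Aqueous acid then protonates furan C5, water adds to the ketene-acetal carbon and the ring B phenol is expelled, which should give the conjugated butenolide.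

Step 11
Reactants: 17 3-[4-(benzyloxy)-2-hydroxy-3-methoxybenzyl]-4-[4-(benzyloxy)-3-methoxybenzyl]furan-2(5H)-one
Product: 20 (3S,4R)-3-[4-(benzyloxy)-2-hydroxy-3-methoxybenzyl]-4-[4-(benzyloxy)-3-methoxybenzyl]dihydrofuran-2(3H)-one (cis), via disodium hydroxy-enoate 18 (not isolated), via disodium hydroxy-butanoate 19 (not isolated)
Conditions: NaOH (2.05 equiv), MeOH–H2O, rt; Ru(OAc)2[(S)-BINAP] (2 mol %), H2 (100 atm), 50 °C; then 2 M aq HCl, THF, rt
Reagents that add atoms: sodium hydroxide [Na+].[OH-] (its oxygen enters the carboxylate and can remain as the carbonyl oxygen after relactonisation)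
Why: saponification opens the lactone to the (Z)-γ-hydroxy carboxylate, whose carboxylate binds ruthenium and directs syn addition of H2 to one face of the tetrasubstituted alkene (carboxylate-directed asymmetric hydrogenation of tetrasubstituted acrylic acids), so that the BINAP ligand sets C4 as R and C3 as S, and acidification recloses the cis-lactone.

Step 12
Reactants: 20 (3S,4R)-cis-lactone
Product: 21 (3R,4R)-3-[4-(benzyloxy)-2-hydroxy-3-methoxybenzyl]-4-[4-(benzyloxy)-3-methoxybenzyl]dihydrofuran-2(3H)-one (trans)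
Conditions: DBU (1.5 equiv), toluene, 80 °C; aq NH4Cl
Reagents that add atoms: none
Why: base-mediated epimerisation through the lactone enolate; C3 should equilibrate to the thermodynamically preferred trans-3,4-dibenzyl arrangement (3R), while C4 has no acidic hydrogen and is untouched.

Step 13
Reactants: 21 (3R,4R)-trans-lactone bis(benzyl ether)
Product: 22 (3R,4R)-3-(2,4-dihydroxy-3-methoxybenzyl)-4-(4-hydroxy-3-methoxybenzyl)dihydrofuran-2(3H)-one
Conditions: H2 (1 atm), 10% Pd/C, EtOAc–EtOH, rt
Reagents that add atoms: none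
Why: hydrogenolysis of the two aryl benzyl ethers over palladium on carbon; the lactone, the methyl ethers and both stereocentres should be unaffected.

Compound list
1 | 2-methoxyresorcinol | COc1c(O)cccc1O | starting material
2 | 2,4-dihydroxy-3-methoxybenzaldehyde | O=Cc1ccc(O)c(OC)c1O | intermediate
3 | 4-(benzyloxy)-2-hydroxy-3-methoxybenzaldehyde | O=Cc1ccc(OCc2ccccc2)c(OC)c1O | intermediate
4 | tert-butyl [3-(benzyloxy)-6-formyl-2-methoxyphenyl] carbonate | O=Cc1ccc(OCc2ccccc2)c(OC)c1OC(=O)OC(C)(C)C | intermediate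
5 | tert-butyl [3-(benzyloxy)-6-(hydroxymethyl)-2-methoxyphenyl] carbonate | OCc1ccc(OCc2ccccc2)c(OC)c1OC(=O)OC(C)(C)C | intermediate
6 | [4-(benzyloxy)-3-methoxyphenyl]methanol | OCc1ccc(OCc2ccccc2)c(OC)c1 | starting material
7 | 1-(benzyloxy)-4-(bromomethyl)-2-methoxybenzene | BrCc1ccc(OCc2ccccc2)c(OC)c1 | intermediate
8 | 1-(benzyloxy)-2-methoxy-4-(prop-2-yn-1-yl)benzene | C#CCc1ccc(OCc2ccccc2)c(OC)c1 | intermediate
9 | {3-[4-(benzyloxy)-3-methoxyphenyl]prop-1-yn-1-yl}magnesium bromide | Br[Mg]C#CCc1ccc(OCc2ccccc2)c(OC)c1 | intermediate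
10 | 3-(benzyloxy)-2-methoxy-6-methylidenecyclohexa-2,4-dien-1-one (ortho-quinone methide) | C=C1C=CC(OCc2ccccc2)=C(OC)C1=O | intermediate
11 | 3-(benzyloxy)-6-{4-[4-(benzyloxy)-3-methoxyphenyl]but-2-yn-1-yl}-2-methoxyphenol | Oc1c(CC#CCc2ccc(OCc3ccccc3)c(OC)c2)ccc(OCc2ccccc2)c1OC | intermediate
12 | N-formyl-DL-alanine | CC(NC=O)C(=O)O | starting material
13 | 3-(benzyloxy)-6-{4-[4-(benzyloxy)-3-methoxyphenyl]but-2-yn-1-yl}-2-methoxyphenyl 2-formamidopropanoate (racemic) | CC(NC=O)C(=O)Oc1c(CC#CCc2ccc(OCc3ccccc3)c(OC)c2)ccc(OCc2ccccc2)c1OC | intermediate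
14 | 5-(3-(benzyloxy)-6-{4-[4-(benzyloxy)-3-methoxyphenyl]but-2-yn-1-yl}-2-methoxyphenoxy)-4-methyl-1,3-oxazole | Cc1ncoc1Oc1c(CC#CCc2ccc(OCc3ccccc3)c(OC)c2)ccc(OCc2ccccc2)c1OC | intermediate
15 | Diels–Alder adduct: 7-oxa-2-azabicyclo[2.2.1]hepta-2,5-diene fused through bridgehead C and alkene C to the 4H-chromene ring (racemic) | CC1=NC2OC13Oc4c(OC)c(OCc5ccccc5)ccc4CC3=C2Cc2ccc(OCc3ccccc3)c(OC)c2 | intermediate
16 | 7-(benzyloxy)-3-[4-(benzyloxy)-3-methoxybenzyl]-8-methoxy-4H-furo[2,3-b]chromene | c1oc2Oc3c(OC)c(OCc4ccccc4)ccc3Cc2c1Cc1ccc(OCc2ccccc2)c(OC)c1 | intermediate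
17 | 3-[4-(benzyloxy)-2-hydroxy-3-methoxybenzyl]-4-[4-(benzyloxy)-3-methoxybenzyl]furan-2(5H)-one | O=C1OCC(Cc2ccc(OCc3ccccc3)c(OC)c2)=C1Cc1ccc(OCc2ccccc2)c(OC)c1O | intermediate
18 | disodium (Z)-2-[4-(benzyloxy)-3-methoxy-2-oxidobenzyl]-3-[4-(benzyloxy)-3-methoxybenzyl]-4-hydroxybut-2-enoate | [Na+].[Na+].[O-]C(=O)/C(Cc1ccc(OCc2ccccc2)c(OC)c1[O-])=C(/Cc1ccc(OCc2ccccc2)c(OC)c1)CO | intermediate
19 | disodium (2S,3R)-2-[4-(benzyloxy)-3-methoxy-2-oxidobenzyl]-3-[4-(benzyloxy)-3-methoxybenzyl]-4-hydroxybutanoate | [Na+].[Na+].COc1cc(C[C@@H](CO)[C@H](Cc2ccc(OCc3ccccc3)c(OC)c2[O-])C(=O)[O-])ccc1OCc1ccccc1 | intermediate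
20 | (3S,4R)-3-[4-(benzyloxy)-2-hydroxy-3-methoxybenzyl]-4-[4-(benzyloxy)-3-methoxybenzyl]dihydrofuran-2(3H)-one (cis) | COc1cc(C[C@H]2COC(=O)[C@H]2Cc2ccc(OCc3ccccc3)c(OC)c2O)ccc1OCc1ccccc1 | intermediate
21 | (3R,4R)-3-[4-(benzyloxy)-2-hydroxy-3-methoxybenzyl]-4-[4-(benzyloxy)-3-methoxybenzyl]dihydrofuran-2(3H)-one (trans) | COc1cc(C[C@H]2COC(=O)[C@@H]2Cc2ccc(OCc3ccccc3)c(OC)c2O)ccc1OCc1ccccc1 | intermediate
22 | (3R,4R)-3-(2,4-dihydroxy-3-methoxybenzyl)-4-(4-hydroxy-3-methoxybenzyl)dihydrofuran-2(3H)-one | COc1cc(C[C@H]2COC(=O)[C@@H]2Cc2ccc(O)c(OC)c2O)ccc1O | target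

Total steps: 13. Longest linear sequence: 11 steps (steps 1–4 and 7–13, from 2-methoxyresorcinol); steps 5 and 6 form the ring A branch.

Steps most likely to fail

Step 11. The tetrasubstituted alkene may bind the ruthenium carboxylate too weakly for hydrogenation to proceed, the two faces may be poorly discriminated, or partial relactonisation before hydrogenation may remove the directing carboxylate. The fallback reduces the intact butenolide by conjugate hydride addition instead. It sets out from 17: Cu(OAc)2, (S)-DTBM-SEGPHOS (or its antipode, chosen to give 4R), diethoxymethylsilane and t-BuOH in toluene should deliver hydride to C4 under ligand control. The phenol is expected to be silylated in the flask, giving the diethoxy(methyl)silyl ether of the C3-epimeric saturated lactone F1. Aqueous NH4F work-up cleaves the silyl ether and leaves a C3-epimer mixture of 20 and 21, which the DBU treatment of step 12 converges on 21, where the fallback rejoins the route.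

Step 9. The tetrahedral intermediate of the cyclodehydration may expel the aryloxide instead of water, collapsing to an azlactone with loss of the phenol, and the acidic medium may erode the benzyl ethers. The fallback closes the ring from an isocyanide instead and sets out from 13. Dehydration of the formamide with POCl3 and Et3N (CH2Cl2, −20 °C) gives the aryl 2-isocyanopropanoate F2. Heating F2 in o-dichlorobenzene at about 150 °C with a catalytic hindered tertiary amine should cycloisomerise it by attack of the ester carbonyl oxygen on the isocyanide carbon and proton shift, as in the isocyanide route to 5-alkoxy-4-methyloxazoles. The fallback comes back at 14, which can be taken into step 10 in the same solvent.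

Step 10. The electron-rich aryloxy-oxazole may ring-open or hydrolyse faster than the unactivated alkyne captures it, or the skipped alkyne may isomerise to an allene at 180 °C. The fallback changes the diene to a thermally robust 1,3,4-oxadiazole that reacts with inverse electron demand and loses dinitrogen irreversibly. It sets out from 11: 1,1'-carbonyldiimidazole (THF, rt) gives the aryl imidazole-1-carboxylate F3, and formic hydrazide converts it into the aryl 2-formylhydrazine-1-carboxylate F4. Cyclodehydration (PPh3, I2, Et3N, CH2Cl2) gives the 2-aryloxy-1,3,4-oxadiazole F5. Thermolysis (o-dichlorobenzene, 200 °C) should effect the tethered [4+2] cycloaddition to the diaza-oxabicyclic adduct F6, which loses dinitrogen. The fallback comes back at the furochromene 16, which is hydrolysed to 17 as in step 10.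

Further compounds
F1 | step 11 | diethoxy(methyl)silyl ether of (4R)-3-[4-(benzyloxy)-2-hydroxy-3-methoxybenzyl]-4-[4-(benzyloxy)-3-methoxybenzyl]dihydrofuran-2(3H)-one (C3 epimer mixture) | COc1cc(C[C@H]2COC(=O)C2Cc2ccc(OCc3ccccc3)c(OC)c2O[Si](C)(OCC)OCC)ccc1OCc1ccccc1
F2 | step 9 | 3-(benzyloxy)-6-{4-[4-(benzyloxy)-3-methoxyphenyl]but-2-yn-1-yl}-2-methoxyphenyl 2-isocyanopropanoate (racemic) | [C-]#[N+]C(C)C(=O)Oc1c(CC#CCc2ccc(OCc3ccccc3)c(OC)c2)ccc(OCc2ccccc2)c1OC
F3 | step 10 | 3-(benzyloxy)-6-{4-[4-(benzyloxy)-3-methoxyphenyl]but-2-yn-1-yl}-2-methoxyphenyl 1H-imidazole-1-carboxylate | O=C(Oc1c(CC#CCc2ccc(OCc3ccccc3)c(OC)c2)ccc(OCc2ccccc2)c1OC)n1ccnc1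
F4 | step 10 | 3-(benzyloxy)-6-{4-[4-(benzyloxy)-3-methoxyphenyl]but-2-yn-1-yl}-2-methoxyphenyl 2-formylhydrazine-1-carboxylate | O=CNNC(=O)Oc1c(CC#CCc2ccc(OCc3ccccc3)c(OC)c2)ccc(OCc2ccccc2)c1OC
F5 | step 10 | 2-(3-(benzyloxy)-6-{4-[4-(benzyloxy)-3-methoxyphenyl]but-2-yn-1-yl}-2-methoxyphenoxy)-1,3,4-oxadiazole | c1nnc(Oc2c(CC#CCc3ccc(OCc4ccccc4)c(OC)c3)ccc(OCc3ccccc3)c2OC)o1
F6 | step 10 | 7-oxa-2,3-diazabicyclo[2.2.1]hepta-2,5-diene adduct fused to the 4H-chromene ring (racemic) | N1=NC2OC13Oc4c(OC)c(OCc5ccccc5)ccc4CC3=C2Cc2ccc(OCc3ccccc3)c(OC)c2
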